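The plan cuts the seven-membered ring (ring B) at C9–C10, its only bond between two unsubstituted methylenes, flanked by quaternary C1 and the tertiary carbinol C8; this is the feature the key step exploits. Ring-closing metathesis of two vinyl groups makes that bond as C9=C10 and, in one operation, converts a monocyclic ketone into the trans-fused hydroazulenone with C1, C5, C6 and C8 already in place. The precursor is a cyclopentanone bearing methyl and vinyl on C1 and, trans to the vinyl, a C5 side chain with a silyl-protected C6 carbinol and the free C8 methyl vinyl carbinol; it comes from a silicon-directed anti-aldol union of a conjugate-addition enolate with an epoxidation-derived aldehyde.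

Key step: step 12

Numbering used for all locants: ring A (five-membered) is C1–C2–C3–C4–C5 and ring B (seven-membered) is C1–C5–C6–C7–C8–C9–C10; C1 carries the angular methyl, C4 the isopropyl carbinol, C6 the ester oxygen, C8 the methyl carbinol.

The carbene ligand in step 6 is taken as whichever antipode delivers the alkenyl group to the enone face that gives the S centre.

Design remark: with a plain vinyl group on C1 the two faces of the C5 enolate differ only as methyl against vinyl, which is not a reliable bias. The vinyl group is therefore carried through the aldol as a bulky 1-(trimethylsilyl)vinyl group and unmasked afterwards (steps 9 and 10), at the cost of two steps.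

Step 1
Reactants: 1 (E)-3-methylpent-2-en-4-yn-1-ol
Product: 2 [(2R,3R)-3-ethynyl-3-methyloxiran-2-yl]methanol
Conditions: Ti(OiPr)4 (10 mol%), D-(−)-diethyl tartrate (12 mol%), t-BuOOH, 4 Å molecular sieves, CH2Cl2, −20 °C
Reagents that add atoms: tert-butyl hydroperoxide, CC(C)(C)OO
Why: Sharpless asymmetric epoxidation of a trisubstituted E allylic alcohol, in which the D-tartrate titanium complex delivers oxygen to the alkene face that gives the (2R,3R) epoxide and so fixes the future C8 configuration under reagent control.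

Step 2
Reactants: 2 [(2R,3R)-3-ethynyl-3-methyloxiran-2-yl]methanol
Product: 3 (S)-3-methylpent-4-yne-1,3-diol
Conditions: NaAlH2(OCH2CH2OMe)2, THF, 0 °C
Reagents that add atoms: none
Why: Hydroxyl-directed reductive opening of a 2,3-epoxy alcohol, in which the aluminate bound at O1 delivers hydride to the less substituted C2, so that the C3–O bond and its configuration are retained and the 1,3-diol results.

Step 3
Reactants: 3 (S)-3-methylpent-4-yne-1,3-diol
Product: 4 (S)-3-methylpent-4-ene-1,3-diol
Conditions: H2 (1 atm), Pd/CaCO3 poisoned with Pb(OAc)2 (Lindlar catalyst), quinoline, EtOAc, rt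
Reagents that add atoms: none
Why: Lindlar semi-hydrogenation stops the terminal alkyne at the vinyl stage and does not touch the tertiary carbinol stereocentre.

Step 4
Reactants: 4 (S)-3-methylpent-4-ene-1,3-diol
Product: 5 (S)-3-methyl-1,3-bis(triethylsilyloxy)pent-4-ene
Conditions: Et3SiOTf, 2,6-lutidine, CH2Cl2, −78 to 0 °C
Reagents that add atoms: triethylsilyl triflate, CC[Si](CC)(CC)OS(=O)(=O)C(F)(F)F
Why: Silyl triflate silylation is strong enough to cap the tertiary as well as the primary hydroxyl.

Step 5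
Reactants: 5 (S)-3-methyl-1,3-bis(triethylsilyloxy)pent-4-ene
Product: 6 (S)-3-methyl-3-(triethylsilyloxy)pent-4-enal
Conditions: (COCl)2, DMSO, CH2Cl2, −78 to −40 °C; Et3N, −78 to 0 °C
Reagents that add atoms: none
Why: Swern oxidation applied to a silyl ether, in which the chlorosulfonium salt cleaves only the unhindered primary triethylsilyl ether and oxidises it in the same flask to the aldehyde (C6), while the tertiary silyl ether at C8 is inert.

Step 6
Reactants: 7 3-methylcyclopent-2-en-1-one; 8 ethynyltrimethylsilane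
Product: 11 (S)-trimethyl({3-methyl-3-[1-(trimethylsilyl)ethenyl]cyclopent-1-en-1-yl}oxy)silane, via alkenylalane 9 (not isolated), via aluminium enolate 10 (not isolated)
Conditions: 8, i-Bu2AlH, hexane/THF, 55 °C; then 7, Cu(OTf)2 (5 mol%), 2-[trans-3-(2,6-diethylphenyl)-4,5-diphenyl-4,5-dihydro-1H-imidazol-3-ium-1-yl]benzenesulfonate (6 mol%, the enantiomer that gives (S)-11), THF, −78 to −15 °C; then Me3SiOTf, −78 to 0 °C
Reagents that add atoms: trimethylsilyl triflate, C[Si](C)(C)OS(=O)(=O)C(F)(F)F
Why: Copper–N-heterocyclic carbene catalysed enantioselective conjugate addition of a silyl-substituted alkenylalane (from hydroalumination of the silylalkyne with aluminium on the silicon-bearing carbon) to a β-substituted cyclic enone sets quaternary C1 under ligand control, and silylation of the aluminium enolate fixes the C4–C5 enolate regiochemistry that deprotonation of the ketone could not give.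

Step 7
Reactants: 11 (S)-trimethyl({3-methyl-3-[1-(trimethylsilyl)ethenyl]cyclopent-1-en-1-yl}oxy)silane; 6 (S)-3-methyl-3-(triethylsilyloxy)pent-4-enal
Product: 14 (2S,3S)-2-[(1S,3S)-1-hydroxy-3-methyl-3-(triethylsilyloxy)pent-4-en-1-yl]-3-methyl-3-[1-(trimethylsilyl)ethenyl]cyclopentan-1-one, via lithium enolate 12 (not isolated), via boron enolate 13 (not isolated)
Conditions: MeLi, THF, 0 °C; (c-C6H11)2BCl, −78 °C; 6, −78 to −20 °C; then pH 7 buffer, MeOH, H2O2, 0 °C
Reagents that add atoms: none
Why: Boron-mediated aldol addition in which the regiodefined cyclic (E) dicyclohexylboron enolate reacts through a chair Zimmerman–Traxler transition state to give the 5,6-anti adduct, while the aldehyde approaches C5 on the face opposite the bulky 1-silylvinyl group (cis to the C1 methyl), so that C5 and C6 are set together relative to C1.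

Step 8
Reactants: 14 (2S,3S)-2-[(1S,3S)-1-hydroxy-3-methyl-3-(triethylsilyloxy)pent-4-en-1-yl]-3-methyl-3-[1-(trimethylsilyl)ethenyl]cyclopentan-1-one
Product: 15 (2S,3S)-2-[(1S,3S)-1-(tert-butyldimethylsilyloxy)-3-methyl-3-(triethylsilyloxy)pent-4-en-1-yl]-3-methyl-3-[1-(trimethylsilyl)ethenyl]cyclopentan-1-one
Conditions: t-BuMe2SiOTf, 2,6-lutidine, CH2Cl2, −78 °C
Reagents that add atoms: tert-butyldimethylsilyl triflate, CC(C)(C)[Si](C)(C)OS(=O)(=O)C(F)(F)F
Why: Silyl triflate silylation of the hindered secondary hydroxyl at low temperature closes the retro-aldol pathway for the later steps without epimerising C5.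

Step 9
Reactants: 15 (2S,3S)-2-[(1S,3S)-1-(tert-butyldimethylsilyloxy)-3-methyl-3-(triethylsilyloxy)pent-4-en-1-yl]-3-methyl-3-[1-(trimethylsilyl)ethenyl]cyclopentan-1-one
Product: 16 (2S,3S)-2-[(1S,3S)-1-(tert-butyldimethylsilyloxy)-3-methyl-3-(triethylsilyloxy)pent-4-en-1-yl]-3-(1-iodoethenyl)-3-methylcyclopentan-1-one
Conditions: N-iodosuccinimide, 2,6-lutidine, (CF3)2CHOH/CH2Cl2, 0 °C
Reagents that add atoms: N-iodosuccinimide, O=C1CCC(=O)N1I
Why: Iododesilylation, in which ipso attack of iodonium on the vinylsilane (β-silicon stabilisation) replaces silicon by iodine, while the less nucleophilic vinyl group next to the C8 ether oxygen and both silyl ethers are left alone under buffered conditions.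

Step 10
Reactants: 16 (2S,3S)-2-[(1S,3S)-1-(tert-butyldimethylsilyloxy)-3-methyl-3-(triethylsilyloxy)pent-4-en-1-yl]-3-(1-iodoethenyl)-3-methylcyclopentan-1-one
Product: 17 (2S,3R)-2-[(1S,3S)-1-(tert-butyldimethylsilyloxy)-3-methyl-3-(triethylsilyloxy)pent-4-en-1-yl]-3-ethenyl-3-methylcyclopentan-1-one
Conditions: Bu3SnH, Pd(PPh3)4 (5 mol%), THF, rt
Reagents that add atoms: none
Why: Palladium-catalysed hydrogenolysis of an alkenyl iodide (oxidative addition, hydride transfer from tin, reductive elimination) gives the parent C1 vinyl group under neutral conditions that spare the ketone, both silyl ethers and the other alkene.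

Step 11
Reactants: 17 (2S,3R)-2-[(1S,3S)-1-(tert-butyldimethylsilyloxy)-3-methyl-3-(triethylsilyloxy)pent-4-en-1-yl]-3-ethenyl-3-methylcyclopentan-1-one
Product: 18 (2S,3R)-2-[(1S,3S)-1-(tert-butyldimethylsilyloxy)-3-hydroxy-3-methylpent-4-en-1-yl]-3-ethenyl-3-methylcyclopentan-1-one
Conditions: HF·pyridine, pyridine, THF, 0 °C
Reagents that add atoms: none
Why: Buffered fluoride cleaves the triethylsilyl ether, which is less hindered at silicon, much faster than the tert-butyldimethylsilyl ether, freeing the C8 hydroxyl that assists the metathesis while C6 stays protected.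

Step 12
Reactants: 18 (2S,3R)-2-[(1S,3S)-1-(tert-butyldimethylsilyloxy)-3-hydroxy-3-methylpent-4-en-1-yl]-3-ethenyl-3-methylcyclopentan-1-one
Product: 19 (1R,5S,6S,8S)-6-(tert-butyldimethylsilyloxy)-8-hydroxy-1,8-dimethyl-trans-bicyclo[5.3.0]dec-9-en-4-one (locants as defined above)
Conditions: second-generation Grubbs catalyst (H2IMes)(PCy3)Cl2Ru=CHPh (10 mol%), CH2Cl2 (0.003 M), 40 °C
Reagents that add atoms: none
Why: Ring-closing olefin metathesis: the ruthenium benzylidene exchanges onto the more accessible C8 vinyl group, helped by the free tertiary allylic hydroxyl, and the resulting alkylidene adds across the C1 vinyl group to a ruthenacyclobutane that collapses to the cis C9=C10 bond and ethylene. The closest known reaction type is cycloheptene formation by metathesis between a vinyl carbinol and a vinyl group on a quaternary carbon. Ring B is closed in the only possible mode, union of the two internal alkene carbons C9 and C10 of a 1,8-diene, and it is annulated trans on the cyclopentanone because the C1 vinyl group and the C5 side chain are already trans. No stereocentre is created, and C1, C5, C6 and C8 pass through unchanged under neutral conditions, so the epimerisable C5 is not touched. The selectivity required is cyclisation over intermolecular metathesis, secured by high dilution, by loss of ethylene and by the fully substituted C1 and C8, which fold the chain and make both vinyl groups poor partners for dimerisation.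

Step 13
Reactants: 19 (1R,5S,6S,8S)-6-(tert-butyldimethylsilyloxy)-8-hydroxy-1,8-dimethyl-trans-bicyclo[5.3.0]dec-9-en-4-one
Product: 20 (1S,5S,6S,8R)-6-(tert-butyldimethylsilyloxy)-8-hydroxy-1,8-dimethyl-trans-bicyclo[5.3.0]decan-4-one
Conditions: H2 (1 atm), [Ir(cod)(PCy3)(py)]PF6 (5 mol%), CH2Cl2, rt
Reagents that add atoms: none
Why: Hydroxyl-directed homogeneous hydrogenation of the hindered cis-disubstituted C9=C10 bond, the only alkene present, creates no stereocentre and leaves the ketone and the silyl ether intact.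

Step 14
Reactants: 20 (1S,5S,6S,8R)-6-(tert-butyldimethylsilyloxy)-8-hydroxy-1,8-dimethyl-trans-bicyclo[5.3.0]decan-4-one
Product: 21 (1S,5S,6S,8R)-6-(tert-butyldimethylsilyloxy)-1,8-dimethyl-4,8-bis(trimethylsilyloxy)-trans-bicyclo[5.3.0]dec-3-ene
Conditions: LiN(i-Pr)2 (3 equiv), Me3SiCl (5 equiv), THF, −78 °C
Reagents that add atoms: chlorotrimethylsilane, C[Si](C)(C)Cl
Why: Kinetic deprotonation with silyl trapping in the same flask removes the unhindered C3 proton and not the congested ring-fusion C5–H, giving the C3=C4 silyl enol ether, and the tertiary C8 alkoxide is silylated in the same operation.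

Step 15
Reactants: 21 (1S,5S,6S,8R)-6-(tert-butyldimethylsilyloxy)-1,8-dimethyl-4,8-bis(trimethylsilyloxy)-trans-bicyclo[5.3.0]dec-3-ene
Product: 22 (1S,5S,6S,8R)-6-(tert-butyldimethylsilyloxy)-1,8-dimethyl-8-(trimethylsilyloxy)-trans-bicyclo[5.3.0]dec-2-en-4-one
Conditions: Pd(OAc)2 (1.1 equiv), MeCN, rt
Reagents that add atoms: none
Why: Saegusa–Ito oxidation, in which the oxa-π-allylpalladium species formed from the silyl enol ether undergoes β-hydride elimination at C2 to give the C2=C3 enone, which cannot migrate further because C1 is quaternary.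

Step 16
Reactants: 22 (1S,5S,6S,8R)-6-(tert-butyldimethylsilyloxy)-1,8-dimethyl-8-(trimethylsilyloxy)-trans-bicyclo[5.3.0]dec-2-en-4-one
Product: 23 (1S,4S,5S,6S,8R)-6-(tert-butyldimethylsilyloxy)-4-isopropyl-1,8-dimethyl-8-(trimethylsilyloxy)-trans-bicyclo[5.3.0]dec-2-en-4-ol
Conditions: i-PrMgCl, CeCl3, THF, −78 °C
Reagents that add atoms: isopropylmagnesium chloride, CC(C)[Mg]Cl
Why: Organocerium 1,2-addition to the enone (weakly basic, so no conjugate addition, enolisation or β-hydride reduction), in which the nucleophile enters C4 on the face of the C5 hydrogen, opposite the C5–C6 bond and the angular methyl, so that isopropyl ends up cis to H5 and the hydroxyl trans to it as in the target.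

Step 17
Reactants: 23 (1S,4S,5S,6S,8R)-6-(tert-butyldimethylsilyloxy)-4-isopropyl-1,8-dimethyl-8-(trimethylsilyloxy)-trans-bicyclo[5.3.0]dec-2-en-4-ol
Product: 24 (1S,4S,5S,6S,8R)-4-isopropyl-1,8-dimethyl-trans-bicyclo[5.3.0]dec-2-ene-4,6,8-triol
Conditions: Bu4NF, THF, rt to 45 °C
Reagents that add atoms: none
Why: Fluoride cleaves both silyl ethers under non-acidic conditions that leave the acid-sensitive tertiary allylic alcohol at C4 untouched.

Step 18
Reactants: 25 vanillic acid (4-hydroxy-3-methoxybenzoic acid)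
Product: 27 4-(tert-butyldimethylsilyloxy)-3-methoxybenzoic acid, via bis-silyl derivative 26 (not isolated)
Conditions: t-BuMe2SiCl, imidazole, DMF, rt; then AcOH/THF/H2O, rt
Reagents that add atoms: tert-butyldimethylsilyl chloride, CC(C)(C)[Si](C)(C)Cl
Why: Silylation of both phenol and acid followed by selective hydrolysis of the far more labile silyl ester masks the phenol so that the acid cannot acylate itself in the coupling.

Step 19
Reactants: 24 (1S,4S,5S,6S,8R)-4-isopropyl-1,8-dimethyl-trans-bicyclo[5.3.0]dec-2-ene-4,6,8-triol; 27 4-(tert-butyldimethylsilyloxy)-3-methoxybenzoic acid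
Product: 29 (1S,4S,5S,6S,8R)-4,8-dihydroxy-4-isopropyl-1,8-dimethyl-trans-bicyclo[5.3.0]dec-2-en-6-yl 4-(tert-butyldimethylsilyloxy)-3-methoxybenzoate, via mixed anhydride 28 (not isolated)
Conditions: 27, 2,4,6-Cl3C6H2COCl, Et3N, toluene, rt; then 24, DMAP, toluene, 40 °C
Reagents that add atoms: none
Why: Yamaguchi esterification through the mixed anhydride and the acylpyridinium ion acylates the only secondary hydroxyl (C6), the tertiary hydroxyls at C4 and C8 being too hindered to react, under basic conditions that do not ionise the allylic C4 carbinol.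

Step 20
Reactants: 29 (1S,4S,5S,6S,8R)-4,8-dihydroxy-4-isopropyl-1,8-dimethyl-trans-bicyclo[5.3.0]dec-2-en-6-yl 4-(tert-butyldimethylsilyloxy)-3-methoxybenzoate
Product: 30 (1S,4S,5S,6S,8R)-4,8-dihydroxy-4-isopropyl-1,8-dimethyl-trans-bicyclo[5.3.0]dec-2-en-6-yl 4-hydroxy-3-methoxybenzoate (CNP0113302.1)
Conditions: Bu4NF, AcOH, THF, 0 °C
Reagents that add atoms: none
Why: Buffered fluoride removes the aryl silyl ether quickly without cleaving the vanillate ester or eliminating the tertiary alcohols.

Compound list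

1 | (E)-3-methylpent-2-en-4-yn-1-ol | C#C/C(C)=C/CO | starting material
2 | [(2R,3R)-3-ethynyl-3-methyloxiran-2-yl]methanol | C#C[C@@]1(C)O[C@@H]1CO | intermediate
3 | (S)-3-methylpent-4-yne-1,3-diol | C#C[C@@](C)(O)CCO | intermediate
4 | (S)-3-methylpent-4-ene-1,3-diol | C=C[C@@](C)(O)CCO | intermediate
5 | (S)-3-methyl-1,3-bis(triethylsilyloxy)pent-4-ene | C=C[C@@](C)(O[Si](CC)(CC)CC)CCO[Si](CC)(CC)CC | intermediate
6 | (S)-3-methyl-3-(triethylsilyloxy)pent-4-enal (C6–C9 aldehyde) | C=C[C@@](C)(O[Si](CC)(CC)CC)CC=O | intermediate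
7 | 3-methylcyclopent-2-en-1-one | CC1=CC(=O)CC1 | starting material
8 | ethynyltrimethylsilane | C#C[Si](C)(C)C | starting material
9 | diisobutyl[1-(trimethylsilyl)ethenyl]aluminium | C=C([Si](C)(C)C)[Al](CC(C)C)CC(C)C | intermediate (not isolated)
10 | diisobutylaluminium (S)-3-methyl-3-[1-(trimethylsilyl)ethenyl]cyclopent-1-en-1-olate | CC(C)C[Al](CC(C)C)OC1=C[C@@](C)(C(=C)[Si](C)(C)C)CC1 | intermediate (not isolated)
11 | (S)-trimethyl({3-methyl-3-[1-(trimethylsilyl)ethenyl]cyclopent-1-en-1-yl}oxy)silane | C[Si](C)(C)OC1=C[C@@](C)(C(=C)[Si](C)(C)C)CC1 | intermediate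
12 | lithium (S)-3-methyl-3-[1-(trimethylsilyl)ethenyl]cyclopent-1-en-1-olate | [Li]OC1=C[C@@](C)(C(=C)[Si](C)(C)C)CC1 | intermediate (not isolated)
13 | dicyclohexyl({(S)-3-methyl-3-[1-(trimethylsilyl)ethenyl]cyclopent-1-en-1-yl}oxy)borane | C1CCCCC1B(C1CCCCC1)OC1=C[C@@](C)(C(=C)[Si](C)(C)C)CC1 | intermediate (not isolated)
14 | (2S,3S)-2-[(1S,3S)-1-hydroxy-3-methyl-3-(triethylsilyloxy)pent-4-en-1-yl]-3-methyl-3-[1-(trimethylsilyl)ethenyl]cyclopentan-1-one | C=C[C@@](C)(O[Si](CC)(CC)CC)C[C@H](O)[C@H]1C(=O)CC[C@]1(C)C(=C)[Si](C)(C)C | intermediate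
15 | (2S,3S)-2-[(1S,3S)-1-(tert-butyldimethylsilyloxy)-3-methyl-3-(triethylsilyloxy)pent-4-en-1-yl]-3-methyl-3-[1-(trimethylsilyl)ethenyl]cyclopentan-1-one | C=C[C@@](C)(O[Si](CC)(CC)CC)C[C@H](O[Si](C)(C)C(C)(C)C)[C@H]1C(=O)CC[C@]1(C)C(=C)[Si](C)(C)C | intermediate
16 | (2S,3S)-2-[(1S,3S)-1-(tert-butyldimethylsilyloxy)-3-methyl-3-(triethylsilyloxy)pent-4-en-1-yl]-3-(1-iodoethenyl)-3-methylcyclopentan-1-one | C=C[C@@](C)(O[Si](CC)(CC)CC)C[C@H](O[Si](C)(C)C(C)(C)C)[C@H]1C(=O)CC[C@]1(C)C(I)=C | intermediate
17 | (2S,3R)-2-[(1S,3S)-1-(tert-butyldimethylsilyloxy)-3-methyl-3-(triethylsilyloxy)pent-4-en-1-yl]-3-ethenyl-3-methylcyclopentan-1-one | C=C[C@@](C)(O[Si](CC)(CC)CC)C[C@H](O[Si](C)(C)C(C)(C)C)[C@H]1C(=O)CC[C@]1(C)C=C | intermediate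
18 | (2S,3R)-2-[(1S,3S)-1-(tert-butyldimethylsilyloxy)-3-hydroxy-3-methylpent-4-en-1-yl]-3-ethenyl-3-methylcyclopentan-1-one (metathesis precursor) | C=C[C@@](C)(O)C[C@H](O[Si](C)(C)C(C)(C)C)[C@H]1C(=O)CC[C@]1(C)C=C | intermediate
19 | (1R,5S,6S,8S)-6-(tert-butyldimethylsilyloxy)-8-hydroxy-1,8-dimethyl-trans-bicyclo[5.3.0]dec-9-en-4-one (trans-fused hydroazulenone, cis C9=C10) | CC(C)(C)[Si](C)(C)O[C@H]1C[C@](C)(O)C=C[C@@]2(C)CCC(=O)[C@H]12 | intermediate
20 | (1S,5S,6S,8R)-6-(tert-butyldimethylsilyloxy)-8-hydroxy-1,8-dimethyl-trans-bicyclo[5.3.0]decan-4-one | CC(C)(C)[Si](C)(C)O[C@H]1C[C@](C)(O)CC[C@@]2(C)CCC(=O)[C@H]12 | intermediate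
21 | (1S,5S,6S,8R)-6-(tert-butyldimethylsilyloxy)-1,8-dimethyl-4,8-bis(trimethylsilyloxy)-trans-bicyclo[5.3.0]dec-3-ene | CC(C)(C)[Si](C)(C)O[C@H]1C[C@](C)(O[Si](C)(C)C)CC[C@@]2(C)CC=C(O[Si](C)(C)C)[C@H]12 | intermediate
22 | (1S,5S,6S,8R)-6-(tert-butyldimethylsilyloxy)-1,8-dimethyl-8-(trimethylsilyloxy)-trans-bicyclo[5.3.0]dec-2-en-4-one | CC(C)(C)[Si](C)(C)O[C@H]1C[C@](C)(O[Si](C)(C)C)CC[C@@]2(C)C=CC(=O)[C@H]12 | intermediate
23 | (1S,4S,5S,6S,8R)-6-(tert-butyldimethylsilyloxy)-4-isopropyl-1,8-dimethyl-8-(trimethylsilyloxy)-trans-bicyclo[5.3.0]dec-2-en-4-ol | CC(C)(C)[Si](C)(C)O[C@H]1C[C@](C)(O[Si](C)(C)C)CC[C@@]2(C)C=C[C@@](O)(C(C)C)[C@H]12 | intermediate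
24 | (1S,4S,5S,6S,8R)-4-isopropyl-1,8-dimethyl-trans-bicyclo[5.3.0]dec-2-ene-4,6,8-triol | O[C@H]1C[C@](C)(O)CC[C@@]2(C)C=C[C@@](O)(C(C)C)[C@H]12 | intermediate
25 | vanillic acid | COc1cc(C(=O)O)ccc1O | starting material
26 | tert-butyldimethylsilyl 4-(tert-butyldimethylsilyloxy)-3-methoxybenzoate | COc1cc(C(=O)O[Si](C)(C)C(C)(C)C)ccc1O[Si](C)(C)C(C)(C)C | intermediate (not isolated)
27 | 4-(tert-butyldimethylsilyloxy)-3-methoxybenzoic acid | COc1cc(C(=O)O)ccc1O[Si](C)(C)C(C)(C)C | intermediate
28 | 4-(tert-butyldimethylsilyloxy)-3-methoxybenzoic 2,4,6-trichlorobenzoic anhydride | COc1cc(C(=O)OC(=O)c2c(Cl)cc(Cl)cc2Cl)ccc1O[Si](C)(C)C(C)(C)C | intermediate (not isolated)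
29 | (1S,4S,5S,6S,8R)-4,8-dihydroxy-4-isopropyl-1,8-dimethyl-trans-bicyclo[5.3.0]dec-2-en-6-yl 4-(tert-butyldimethylsilyloxy)-3-methoxybenzoate | COc1cc(C(=O)O[C@H]2C[C@](C)(O)CC[C@@]3(C)C=C[C@@](O)(C(C)C)[C@H]23)ccc1O[Si](C)(C)C(C)(C)C | intermediate
30 | (1S,4S,5S,6S,8R)-4,8-dihydroxy-4-isopropyl-1,8-dimethyl-trans-bicyclo[5.3.0]dec-2-en-6-yl 4-hydroxy-3-methoxybenzoate (CNP0113302.1) | COc1cc(C(=O)O[C@H]2C[C@](C)(O)CC[C@@]3(C)C=C[C@@](O)(C(C)C)[C@H]23)ccc1O | target

Total step count: 20.
Longest linear sequence: 18 steps (steps 1–5, 7–17, 19 and 20).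

Steps most likely to fail

Step 12 (ring closure). What may go wrong: after loading on the C8 vinyl group the alkylidene fails to close onto the neopentyl C1 vinyl group, which sits beside the bulky C6 silyl ether, so that intermolecular metathesis of the carbinol vinyl groups takes over. The fallback changes substrate and sequence, not the catalyst, and sets out from 17. Bu4NF in THF removes both silyl ethers to give (2S,3R)-2-[(1S,3S)-1,3-dihydroxy-3-methylpent-4-en-1-yl]-3-ethenyl-3-methylcyclopentan-1-one F1, in which nothing crowds the C1 vinyl group and the C6 hydroxyl can hydrogen-bond to the ketone and fold the chain. Ring closure with the same ruthenium benzylidene under dilution should give (1R,5S,6S,8S)-6,8-dihydroxy-1,8-dimethyl-trans-bicyclo[5.3.0]dec-9-en-4-one F2. Silylation of the secondary hydroxyl alone (t-BuMe2SiOTf, 2,6-lutidine, −78 °C) comes back to the route at 19.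

Step 7 (aldol union). What may go wrong: slow addition of the encumbered dicyclohexylboron enolate at C5, which lies between the carbonyl and the fully substituted C1, or incomplete lithium-to-boron exchange followed by proton transfer from the enolisable aldehyde and erosion of the anti selectivity. The fallback activates the electrophile instead of the nucleophile and sets out from 11 and 6. BF3·OEt2 in CH2Cl2 at −78 °C promotes the Mukaiyama addition of the enol silane itself through an open transition state, in which the 1-silylvinyl group still blocks one face of C5. This returns directly to 14; simple diastereoselection at C6 then rests on the open transition state, and chromatographic removal of a C6 epimer may be needed. No new compound is made.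

Step 6 (quaternary centre). What may go wrong: insufficient enantioface discrimination on the flat five-membered enone, or transfer of isobutyl or hydride from the alane in competition with the alkenyl group. The fallback is a stoichiometric racemic addition with the enantiopure aldehyde as resolving partner, and sets out from 7. [1-(Trimethylsilyl)ethenyl]magnesium bromide F3, made from commercial (1-bromoethenyl)trimethylsilane and Mg, is added with CuBr·SMe2 (10 mol%) and Me3SiCl in THF at −78 °C to give racemic trimethyl({3-methyl-3-[1-(trimethylsilyl)ethenyl]cyclopent-1-en-1-yl}oxy)silane F4. The boron aldol of step 7 (through racemic 12 and 13) with enantiopure 6 should then give 14 together with (2R,3R)-2-[(1R,3S)-1-hydroxy-3-methyl-3-(triethylsilyloxy)pent-4-en-1-yl]-3-methyl-3-[1-(trimethylsilyl)ethenyl]cyclopentan-1-one F5, built on the antipodal ring. The two are diastereomers and are separated by chromatography; the route is rejoined at 14.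

Further compounds

F1 | step 12 | (2S,3R)-2-[(1S,3S)-1,3-dihydroxy-3-methylpent-4-en-1-yl]-3-ethenyl-3-methylcyclopentan-1-one | C=C[C@@](C)(O)C[C@H](O)[C@H]1C(=O)CC[C@]1(C)C=C
F2 | step 12 | (1R,5S,6S,8S)-6,8-dihydroxy-1,8-dimethyl-trans-bicyclo[5.3.0]dec-9-en-4-one | O[C@H]1C[C@](C)(O)C=C[C@@]2(C)CCC(=O)[C@H]12
F0 | step 7 | none | none
F3 | step 6 | [1-(trimethylsilyl)ethenyl]magnesium bromide | C=C([Si](C)(C)C)[Mg]Br
F4 | step 6 | racemic trimethyl({3-methyl-3-[1-(trimethylsilyl)ethenyl]cyclopent-1-en-1-yl}oxy)silane | C[Si](C)(C)OC1=CC(C)(C(=C)[Si](C)(C)C)CC1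
F5 | step 6 | (2R,3R)-2-[(1R,3S)-1-hydroxy-3-methyl-3-(triethylsilyloxy)pent-4-en-1-yl]-3-methyl-3-[1-(trimethylsilyl)ethenyl]cyclopentan-1-one | C=C[C@@](C)(O[Si](CC)(CC)CC)C[C@@H](O)[C@@H]1C(=O)CC[C@@]1(C)C(=C)[Si](C)(C)C
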